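# Proposed total synthesis of isodihydromaldoxin (19)

**Locants used throughout.** Ring A: C1 carries the ether oxygen, C2 the methoxy group, C3 hydrogen, C4 the hydroxyl, C5 hydrogen, C6 the methyl ester. Ring B: C1' carries the ether oxygen, C2' hydrogen, C3' the methyl group, C4' chlorine, C5' the hydroxyl, C6' the carboxyl group.

**Compound numbers (full list with SMILES after the steps).** 1 o-vanillic acid; 2 aryl sulfate formed in the flask; 3 2,5-dihydroxy-3-methoxybenzoic acid; 4 its methyl ester; 5 ring A phenol (4-O-benzyl); 6 dibenzyl malonate; 7 dibenzyl acetylmalonate; 8 its enol tosylate; 9 aryloxy ethylidene malonate; 10 silyl ketene acetal diene; 11 chloromethyl phenyl sulfoxide; 12 acetaldehyde; 13 chlorohydrin; 14 its mesylate; 15 (Z)-chlorovinyl sulfoxide; 16 cycloadduct; 17 chloro sulfinyl cyclohexenone; 18 protected diaryl ether; 19 target.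

## Analysis of the target

Compound 19 is a diaryl ether built from two benzene rings; it contains no stereocentre, and because ring B has only one ortho substituent larger than hydrogen, no stable atropisomers about the ether axis need be considered. Ring A is a 1,2,4,6-tetrasubstituted benzoate whose ether oxygen at C1 is flanked by the C2 methoxy group and the C6 methyl ester, and ring B is pentasubstituted, with the ether oxygen, H, CH3, Cl, OH and CO2H running from C1' to C6'. The sensitive points are two carboxyl groups that must end up differentiated (methyl ester on ring A, free acid on ring B), an aryl chloride that rules out forcing reductive conditions, and an electron-rich hydroquinone-type ring A. Two things make the synthesis hard: the ether links a doubly ortho-substituted, hydrogen-bonded phenol oxygen to a ring B carbon next to a carboxyl group, and chlorine must be placed at C4' and not at C2', although both positions are activated towards electrophiles by an oxygen substituent in the ortho or para position. The strategy rests on the following feature of ring B: C3' (methyl) and C4' (chlorine) form an adjacent two-carbon unit, bounded by C2'–H and by the hydroxyl carbon C5', and the remaining four carbons C2'–C1'(OAr)–C6'(CO2R)–C5'(O) are the carbon chain of an acetylmalonate enol ether. Ring B can therefore be assembled from a four-carbon diene that already carries the ether oxygen and a two-carbon alkyne equivalent that carries methyl and chlorine.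

## Retrosynthetic reasoning

**19 ⇒ 18.** The last operation removes only protecting groups: the two O–benzyl bonds (ring B ester, ring A C4 ether) are cut. Keeping the ring A carboxyl as a methyl ester and the ring B carboxyl as a benzyl ester from the start solves the differentiation of the two acids without any late esterification. The forward reaction has to cleave benzyl groups without touching the C4'–Cl bond, the methyl ether or the methyl ester, which points to Lewis acid cleavage rather than hydrogenolysis.

**18 ⇒ 10 + 15.** Ring B is opened at C2'–C3' and C4'–C5'. This cut separates the methyl/chloro pair from the oxygenated four-carbon chain, so the position of chlorine between methyl and hydroxyl follows from the orientation of a cycloaddition and not from an electrophilic substitution. Cutting the ether bond O–C1' on the finished arene instead would require a hindered aryl–oxygen coupling and a ready-made pentasubstituted ring B. Forward, the ketene acetal diene 10 has to add the vinyl sulfoxide 15 with its CH2 terminus on the methyl-bearing carbon. The cycloadduct 16 must then collapse at its silyl ketal carbon to the ketone 17 and lose its sulfinyl group by syn elimination, with chlorine retained, so that the ring aromatises to the free C5' phenol of 18.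

**10 ⇒ 9.** The diene is the silyl dienol ether of the alkylidene malonate 9; the O–Si bond and one C2'–H bond are cut. The forward reaction must remove a proton from the methyl group of 9 and silylate on oxygen before the extended enolate can expel the aryloxy group.

**9 ⇒ 8 + 5.** The ether bond O–C1' is cut while C1' is still the β-carbon of an alkylidene malonate. At this stage it is a strongly electrophilic sp2 carbon, and the crowded phenol 5 can be introduced by addition–elimination on the enol tosylate 8 without any metal-mediated arylation. This is the main gain of building ring B after the ether.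

**8 ⇒ 7 ⇒ 6.** The enol O–S bond is cut first, then the C1'–C6' bond between the acetyl group and the malonate carbon. Both forward reactions are standard operations on dibenzyl malonate 6, and the two identical ester groups of 7, 8 and 9 remove any question of alkene geometry.

**5 ⇒ 4 ⇒ 3 ⇒ 1.** On ring A the O–benzyl bond, the ester O–CH3 bond and the C4–O bond are cut in turn. The C4 oxygen is introduced para to the phenol oxygen of o-vanillic acid 1 via the aryl sulfate 2. This position is the only free one that the phenoxide activates, and the C1 hydroxyl of 4 is hydrogen-bonded and hindered, so that benzylation should occur at C4–OH.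

**15 ⇒ 13 ⇒ 11 + 12.** The C3'=C4' double bond of the dienophile is traced back to the β-hydroxy sulfoxide 13 through its mesylate 14, a dehydration in the forward sense. The C3'–C4' bond of 13 is then cut to the carbanion of 11 and the aldehyde 12. The forward sequence must deliver the alkene with methyl trans to the sulfinyl group.

## Alternatives that were turned down

**Alternative 1:** Ring A, not ring B, is constructed, by a Danheiser benzannulation. The disconnection cuts C2–C3, C4–C5 and C1–C2 of ring A; the C5–C6 bond arises in a Wolff shift. In the forward direction, irradiation of methyl 3-[2-(tert-butoxycarbonyl)-4-chloro-3-methoxy-5-methylphenoxy]-2-(diazoacetyl)prop-2-enoate A2 triggers the Wolff rearrangement to an aryloxy-substituted vinylketene. This adds (triisopropylsilyloxy)acetylene A3 to give a cyclobutenone (C2–C3 and C4–C5), which opens and closes in a six-electron electrocyclisation (C1–C2). The product is tert-butyl 3-chloro-6-[2-hydroxy-6-(methoxycarbonyl)-4-(triisopropylsilyloxy)phenoxy]-2-methoxy-4-methylbenzoate A1.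

- For it: the two ring A oxygens emerge differentiated (free C2–OH for methylation, silylated C4–O), and the benzannulation of vinylketenes with silyloxyalkynes is an established reaction class with dependable regiochemistry. On precedent for the key step this alternative is stronger than the chosen route.
- Against it: ring B must be brought in as a complete, pentasubstituted phenol, so the real regiochemical problem of the target, chlorine at C4' rather than C2', is moved into a starting material and not solved. A2 is a doubly activated β-aryloxy enone in which the ring B aryloxide is a leaving group, and it needs several steps. After the key step, A1 still requires O-methylation at C2, desilylation, cleavage of the tert-butyl ester and selective cleavage of the C5' methyl ether.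
- Comparison: the chosen route sets the chlorine position by construction and needs one step after ring formation, at the price of a less precedented cycloaddition.

**Alternative 2:** The bonds O–C1' and C6'–CO2H are cut, leading back to a ring B aryne across C1'/C6'. Forward, fluoride releases the aryne from 4-chloro-3-methoxy-5-methyl-2-(trimethylsilyl)phenyl trifluoromethanesulfonate A5. The phenoxide of 2-(dimethoxymethyl)-6-methoxy-4-(methoxymethoxy)phenol A6 adds at C1', and the C6' aryl anion is carboxylated in the same flask. The product is 3-chloro-6-[2-(dimethoxymethyl)-6-methoxy-4-(methoxymethoxy)phenoxy]-2-methoxy-4-methylbenzoic acid A4.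

- For it: this is the most convergent plan. Two bonds, including the hindered ether bond, are made in one mild operation from two arene halves, and the methoxy group next to the aryne directs the nucleophile to the distal carbon reliably. On convergence it is stronger than the chosen route.
- Against it: a doubly ortho-substituted phenoxide is a weak partner for an aryne, and the basic C6' anion is more readily protonated than carboxylated. Ring A cannot carry its ester through the step (the anion would attack it), hence the acetal and the methoxymethyl ether in A6. That adds acetal hydrolysis, oxidation, an esterification that must distinguish the ring A acid from the ring B acid, two deprotections and the C5' demethylation. A5 again presupposes a ring B with chlorine, methyl and oxygen already in place.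
- Comparison: the chosen route is linear through ring B, but it has a single final deprotection, never has to tell two free carboxyl groups apart, and fixes the chlorine position in the ring-forming step.

**Alternative 3:** Ring B is cut at C5'–C6' and C3'–C4', which leads to benzyl 4-[4-(benzyloxy)-2-methoxy-6-(methoxycarbonyl)phenoxy]-6-methyl-2-oxo-2H-pyran-3-carboxylate A8 and 2-chloro-1,1-dimethoxyethene A9. Forward, the electron-poor pyrone adds the ketene acetal across its C3 and C6 termini; the bridged lactone extrudes its carboxyl bridge and then gives up one methoxy group to aromatise. The product is benzyl 6-[4-(benzyloxy)-2-methoxy-6-(methoxycarbonyl)phenoxy]-3-chloro-2-methoxy-4-methylbenzoate A7.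

- For it: cycloaddition of 3-alkoxycarbonyl-2-pyrones with ketene acetals followed by decarboxylative aromatisation is known chemistry. The chlorine position is again set by construction, and the end game is equally short. On precedent this alternative is stronger than the chosen route, and on step count it is its equal.
- Against it: in A8 the aryloxy group sits on C4, an electrophilic vinylogous acyl carbon. The nucleophilic ketene acetal A9 and the alcohol released at the required temperature can displace the ring A aryloxide there. The donor at C4 and the methyl group at C6 both lower the reactivity of the pyrone at the carbon that must be attacked. The allylic chloride of the decarboxylated intermediate can ionise before aromatisation. The final Lewis acid step on A7 must cleave the C5' methyl ether while sparing the C2 methyl ether of ring A.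
- Comparison: the chosen route offers a diene in which the aryloxy carbon is an internal, non-electrophilic position, so the ether bond is not at risk during ring formation. It also gives the C5' hydroxyl free, so that no methyl ether has to be cleaved at all.

Key step: step 10

## Route

Assumption: sulfoxides 11 and 13–17 are racemic at sulfur, and 13, 14, 16 and 17 are diastereomer mixtures. Their SMILES therefore carry no stereodescriptors; only the alkene geometry of 15 is specified.

Step 1
Reactants: 1 2-hydroxy-3-methoxybenzoic acid (o-vanillic acid)
Product: 3 2,5-dihydroxy-3-methoxybenzoic acid, via 2-hydroxy-3-methoxy-5-(sulfooxy)benzoic acid 2 (not isolated)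
Conditions: K2S2O8, aq NaOH, 0 → 20 °C; then HCl, 90 °C
Reagents that add atoms: dipotassium peroxodisulfate (K2S2O8), [K+].[K+].[O-]S(=O)(=O)OOS(=O)(=O)[O-]
Why: Elbs persulfate oxidation: the phenoxide attacks a peroxide oxygen through the only free activated position, para to the phenol oxygen (C4 of ring A, both ortho positions being occupied), and acid hydrolysis of aryl sulfate 2 should release the hydroquinone.

Step 2
Reactants: 3 2,5-dihydroxy-3-methoxybenzoic acid
Product: 4 methyl 2,5-dihydroxy-3-methoxybenzoate
Conditions: MeOH, H2SO4 (cat.), reflux, under N2
Reagents that add atoms: methanol, CO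
Why: Fischer esterification; the phenolic hydroxyls are inert to acid-catalysed methanolysis and the hydroquinone is kept from air.

Step 3
Reactants: 4 methyl 2,5-dihydroxy-3-methoxybenzoate
Product: 5 methyl 5-(benzyloxy)-2-hydroxy-3-methoxybenzoate
Conditions: BnBr (1.05 equiv), K2CO3, acetone, 23 → 56 °C, under N2
Reagents that add atoms: benzyl bromide, BrCc1ccccc1
Why: Williamson ether synthesis that should select the C4 hydroxyl of ring A, because the C1 hydroxyl is tied up in a hydrogen bond to the ester carbonyl and is flanked by two ortho substituents, as in the known selective 5-O-alkylation of gentisate esters.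

Step 4
Reactants: 6 dibenzyl malonate
Product: 7 dibenzyl 2-acetylpropanedioate
Conditions: AcCl, MgCl2, Et3N, MeCN, 0 → 23 °C; then 1 M HCl
Reagents that add atoms: acetyl chloride, CC(Cl)=O
Why: C-acylation of a malonate through its magnesium enolate (soft enolisation with MgCl2 and Et3N); chelation of the acylated enolate to magnesium suppresses O-acylation and a second acylation.

Step 5
Reactants: 7 dibenzyl 2-acetylpropanedioate
Product: 8 dibenzyl 2-{1-[(4-methylbenzenesulfonyl)oxy]ethylidene}propanedioate
Conditions: TsCl, Et3N, N-methylimidazole (cat.), CH2Cl2, 0 °C
Reagents that add atoms: 4-methylbenzenesulfonyl chloride, Cc1ccc(cc1)S(Cl)(=O)=O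
Why: O-sulfonylation of the fully enolised tricarbonyl compound gives the enol tosylate; the two identical ester groups leave no alkene isomers.

Step 6
Reactants: 8 dibenzyl 2-{1-[(4-methylbenzenesulfonyl)oxy]ethylidene}propanedioate; 5 methyl 5-(benzyloxy)-2-hydroxy-3-methoxybenzoate
Product: 9 dibenzyl 2-{1-[4-(benzyloxy)-2-methoxy-6-(methoxycarbonyl)phenoxy]ethylidene}propanedioate
Conditions: Cs2CO3, MeCN, 23 → 50 °C
Reagents that add atoms: none
Why: Nucleophilic vinylic substitution by addition–elimination at the doubly activated β-carbon of the alkylidene malonate; an elimination–addition path through the allenyl malonate would lead to the same product, so both mechanisms converge on 9.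

Step 7
Reactants: 9 dibenzyl 2-{1-[4-(benzyloxy)-2-methoxy-6-(methoxycarbonyl)phenoxy]ethylidene}propanedioate
Product: 10 benzyl 3-[4-(benzyloxy)-2-methoxy-6-(methoxycarbonyl)phenoxy]-2-[benzyloxy(trimethylsilyloxy)methylidene]but-3-enoate
Conditions: Me3SiCl, then LiN(iPr)2, THF, −78 °C (in situ quench); evaporation, pentane extraction under argon, used at once
Reagents that add atoms: chlorotrimethylsilane, C[Si](C)(C)Cl
Why: Deprotonation of the methyl group of the alkylidene malonate and O-silylation of the extended enolate (silyl dienol ether formation); the silyl chloride is present from the start so that the lithium dienolate is trapped before it can expel aryloxide, and a silyl shift between the two benzyl ester oxygens is degenerate.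

Step 8
Reactants: 11 chloromethyl phenyl sulfoxide; 12 acetaldehyde
Product: 13 1-chloro-1-(phenylsulfinyl)propan-2-ol (diastereomer mixture)
Conditions: LiN(iPr)2, THF, −78 °C; then 12; sat. aq NH4Cl at −78 °C
Reagents that add atoms: none
Why: Addition of the α-chloro α-sulfinyl carbanion to the aldehyde; the cold quench keeps the chlorohydrin alkoxide from closing to an epoxy sulfoxide (Darzens pathway).

Step 9
Reactants: 13 1-chloro-1-(phenylsulfinyl)propan-2-ol
Product: 15 (Z)-1-chloro-1-(phenylsulfinyl)prop-1-ene, via 1-chloro-1-(phenylsulfinyl)propan-2-yl methanesulfonate 14 (not isolated)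
Conditions: MsCl, Et3N, CH2Cl2, 0 °C; then DBU, 0 → 23 °C; chromatographic separation from the E isomer
Reagents that add atoms: none
Why: Mesylation and E1cB elimination through the carbanion stabilised by sulfinyl and chlorine; all diastereomers of 14 pass through the same carbanion, and the alkene with methyl trans to the bulkier sulfinyl group (the Z isomer, with H cis to sulfur) should predominate.

Step 10
Reactants: 10 benzyl 3-[4-(benzyloxy)-2-methoxy-6-(methoxycarbonyl)phenoxy]-2-[benzyloxy(trimethylsilyloxy)methylidene]but-3-enoate; 15 (Z)-1-chloro-1-(phenylsulfinyl)prop-1-ene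
Product: 18 benzyl 6-[4-(benzyloxy)-2-methoxy-6-(methoxycarbonyl)phenoxy]-3-chloro-2-hydroxy-4-methylbenzoate, via silyl ketal cycloadduct 16 (not isolated), via chloro sulfinyl cyclohexenone 17 (not isolated)
Conditions: 15 (2 equiv), CaCO3, PhMe, 110 °C, sealed tube; then 1 M HCl, THF, 23 °C
Reagents that add atoms: none
Why: Proposed new method: the CH2 terminus of the 1-benzyloxy-1-silyloxy diene 10, where its HOMO coefficient is largest, should bond to the methyl-bearing β-carbon of vinyl sulfoxide 15 while the ketene acetal carbon bonds to the chloro sulfinyl carbon, in a concerted but asynchronous, suprafacial [4+2] cycloaddition. The closest known reaction type is the Diels–Alder addition of vinylketene silyl acetals to phenyl vinyl sulfoxide, which acts as an alkyne equivalent through loss of sulfenic acid; new here are the α-chloro, β-methyl substitution of the dienophile and the 2-ester, 3-aryloxy substitution of the diene. Ring B is closed as a six-membered carbocycle by this intermolecular cycloaddition, the two new σ bonds being C2'–C3' and C4'–C5'. The silyl ketal carbon C5' of 16 then expels benzyl trimethylsilyl ether to give ketone 17, the sulfinyl group leaves together with the C3' hydrogen in a thermal five-centre syn elimination, and the cross-conjugated dienone so formed tautomerises through its C2' methylene to the phenol, the brief acidic work-up removing any remaining silyl group. The stereocentres created in 16 (C3', C4', C5', besides sulfur) are all destroyed, and the only relationship that matters is the cis arrangement of C3'–H and the sulfinyl group, which the Z geometry of 15 carries into the adduct and which the syn elimination requires. The step needs regioselectivity, so that chlorine lies between methyl and hydroxyl, and the opposed polarisation of the ketene acetal and of the β-substituted vinyl sulfoxide secures it. It also needs chemoselectivity between loss of PhSOH and loss of HCl, which the neutral, CaCO3-buffered thermal conditions secure, because the intramolecular sulfoxide elimination needs no base whereas dehydrochlorination does.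

Step 11
Reactants: 18 benzyl 6-[4-(benzyloxy)-2-methoxy-6-(methoxycarbonyl)phenoxy]-3-chloro-2-hydroxy-4-methylbenzoate
Product: 19 3-chloro-2-hydroxy-6-[4-hydroxy-2-methoxy-6-(methoxycarbonyl)phenoxy]-4-methylbenzoic acid (isodihydromaldoxin)
Conditions: BCl3, C6HMe5, CH2Cl2, −78 → −20 °C; then MeOH, H2O
Reagents that add atoms: none
Why: Lewis acid debenzylation: BCl3 binds the salicylate chelate and the ether oxygen and ionises both O–benzyl bonds, pentamethylbenzene captures the benzyl cations by Friedel–Crafts alkylation, and at low temperature the methyl ester and the methyl ether, which is not chelated to a carbonyl group, should remain.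

## Compound list

1 | 2-hydroxy-3-methoxybenzoic acid (o-vanillic acid) | COc1cccc(C(=O)O)c1O | starting material
2 | 2-hydroxy-3-methoxy-5-(sulfooxy)benzoic acid | COc1cc(OS(=O)(=O)O)cc(C(=O)O)c1O | intermediate
3 | 2,5-dihydroxy-3-methoxybenzoic acid | COc1cc(O)cc(C(=O)O)c1O | intermediate
4 | methyl 2,5-dihydroxy-3-methoxybenzoate | COC(=O)c1cc(O)cc(OC)c1O | intermediate
5 | methyl 5-(benzyloxy)-2-hydroxy-3-methoxybenzoate | COC(=O)c1cc(OCc2ccccc2)cc(OC)c1O | intermediate
6 | dibenzyl malonate | O=C(CC(=O)OCc1ccccc1)OCc1ccccc1 | starting material
7 | dibenzyl 2-acetylpropanedioate | CC(=O)C(C(=O)OCc1ccccc1)C(=O)OCc1ccccc1 | intermediate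
8 | dibenzyl 2-{1-[(4-methylbenzenesulfonyl)oxy]ethylidene}propanedioate | CC(OS(=O)(=O)c1ccc(C)cc1)=C(C(=O)OCc1ccccc1)C(=O)OCc1ccccc1 | intermediate
9 | dibenzyl 2-{1-[4-(benzyloxy)-2-methoxy-6-(methoxycarbonyl)phenoxy]ethylidene}propanedioate | CC(Oc1c(OC)cc(OCc2ccccc2)cc1C(=O)OC)=C(C(=O)OCc1ccccc1)C(=O)OCc1ccccc1 | intermediate
10 | benzyl 3-[4-(benzyloxy)-2-methoxy-6-(methoxycarbonyl)phenoxy]-2-[benzyloxy(trimethylsilyloxy)methylidene]but-3-enoate | C=C(Oc1c(OC)cc(OCc2ccccc2)cc1C(=O)OC)C(C(=O)OCc1ccccc1)=C(OCc1ccccc1)O[Si](C)(C)C | intermediate
11 | chloromethyl phenyl sulfoxide (racemic) | ClCS(=O)c1ccccc1 | starting material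
12 | acetaldehyde | CC=O | starting material
13 | 1-chloro-1-(phenylsulfinyl)propan-2-ol (diastereomer mixture) | CC(O)C(Cl)S(=O)c1ccccc1 | intermediate
14 | 1-chloro-1-(phenylsulfinyl)propan-2-yl methanesulfonate (diastereomer mixture) | CC(OS(C)(=O)=O)C(Cl)S(=O)c1ccccc1 | intermediate
15 | (Z)-1-chloro-1-(phenylsulfinyl)prop-1-ene (racemic at sulfur; methyl cis to chlorine) | C/C=C(\Cl)S(=O)c1ccccc1 | intermediate
16 | benzyl 2-[4-(benzyloxy)-2-methoxy-6-(methoxycarbonyl)phenoxy]-6-(benzyloxy)-5-chloro-4-methyl-5-(phenylsulfinyl)-6-(trimethylsilyloxy)cyclohex-1-ene-1-carboxylate (C4–H cis to the sulfinyl group; mixture at C6 and sulfur) | COC(=O)c1cc(OCc2ccccc2)cc(OC)c1OC1=C(C(=O)OCc2ccccc2)C(OCc2ccccc2)(O[Si](C)(C)C)C(Cl)(S(=O)c2ccccc2)C(C)C1 | intermediate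
17 | benzyl 2-[4-(benzyloxy)-2-methoxy-6-(methoxycarbonyl)phenoxy]-5-chloro-4-methyl-6-oxo-5-(phenylsulfinyl)cyclohex-1-ene-1-carboxylate (C4–H cis to the sulfinyl group) | COC(=O)c1cc(OCc2ccccc2)cc(OC)c1OC1=C(C(=O)OCc2ccccc2)C(=O)C(Cl)(S(=O)c2ccccc2)C(C)C1 | intermediate
18 | benzyl 6-[4-(benzyloxy)-2-methoxy-6-(methoxycarbonyl)phenoxy]-3-chloro-2-hydroxy-4-methylbenzoate | COC(=O)c1cc(OCc2ccccc2)cc(OC)c1Oc1cc(C)c(Cl)c(O)c1C(=O)OCc1ccccc1 | intermediate
19 | 3-chloro-2-hydroxy-6-[4-hydroxy-2-methoxy-6-(methoxycarbonyl)phenoxy]-4-methylbenzoic acid (isodihydromaldoxin) | COC(=O)c1cc(O)cc(OC)c1Oc1cc(C)c(Cl)c(O)c1C(=O)O | target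

## Step count and risk

Total: 11 steps. Longest linear sequence: 7 steps (steps 1, 2, 3, 6, 7, 10, 11, from 1). The branch from 6 has 6 steps to the target and the branch from 11 has 4.

**Step 10 (key step, proposed new method).** The likeliest failure is that no cycloaddition takes place. The sulfinyl group is a weak acceptor, the β-methyl group slows the dienophile further, and the C2 ester attenuates the diene. Under prolonged heating the diene would then be protodesilylated back to 9 by the phenolic product and by the sulfenic acid. A stepwise Michael pathway that scrambles the cis relationship of C3'–H and sulfur would also stall the elimination. If the ketal partitions towards loss of silanol, the C5' oxygen stays benzylated, which step 11 corrects. Fallback, using known reaction types, which builds ring B from an electron-poor diene and an electron-rich dienophile instead: 6 is C-acylated with diketene (C=C1CC(=O)O1; NaH, THF, 0 → 23 °C, then HCl), and the acetoacetylmalonate so formed lactonises to benzyl 4-hydroxy-6-methyl-2-oxo-2H-pyran-3-carboxylate F1. TsCl and Et3N in CH2Cl2 give benzyl 6-methyl-4-[(4-methylbenzenesulfonyl)oxy]-2-oxo-2H-pyran-3-carboxylate F2. Phenol 5 with Cs2CO3 in MeCN should displace the sulfonate by addition–elimination and give benzyl 4-[4-(benzyloxy)-2-methoxy-6-(methoxycarbonyl)phenoxy]-6-methyl-2-oxo-2H-pyran-3-carboxylate F3, which is the same compound as A8. Heating F3 with 2-chloro-1,1-dimethoxyethene A9 in toluene at 110 °C should give, by cycloaddition, decarboxylation and loss of one methoxy group, benzyl 6-[4-(benzyloxy)-2-methoxy-6-(methoxycarbonyl)phenoxy]-3-chloro-2-methoxy-4-methylbenzoate F4, which is the same compound as A7. BCl3 and C6HMe5 in CH2Cl2, warmed from −78 to 0 °C, should then cleave both benzyl groups and the C5' methyl ether, which is chelated to the neighbouring ester, and the route is rejoined at 19. The cost is four extra steps and the exposure of the aryloxy group on the electrophilic C4 of F3 to displacement.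

**Step 7.** The lithium dienolate may expel the ring A aryloxide (reverse of the addition to an allenyl malonate), and the trimethylsilyl ketene acetal may be hydrolysed during isolation. Fallback without a metal dienolate: 9 is treated with TBSOTf and Et3N in CH2Cl2 at 0 °C (soft enolisation). This should give benzyl 3-[4-(benzyloxy)-2-methoxy-6-(methoxycarbonyl)phenoxy]-2-[benzyloxy(tert-butyldimethylsilyloxy)methylidene]but-3-enoate F5, a more robust diene. It enters the cycloaddition with 15 in place of 10 and gives benzyl 2-[4-(benzyloxy)-2-methoxy-6-(methoxycarbonyl)phenoxy]-6-(benzyloxy)-6-(tert-butyldimethylsilyloxy)-5-chloro-4-methyl-5-(phenylsulfinyl)cyclohex-1-ene-1-carboxylate F6. Loss of the benzyl silyl ether returns the sequence to 17 and so to 18.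

**Step 6.** The phenoxide of 5 is hindered and may attack the sulfonyl sulfur of 8 instead of the β-carbon; this sulfonyl transfer would give back the enolate of 7. Fallback with an electrophile that has no sulfur: 7 is converted with POCl3 and Bu3N (toluene, 90 °C) into dibenzyl 2-(1-chloroethylidene)propanedioate F7, a vinylogous acid chloride. The sodium salt of 5 (NaH, THF, 0 → 23 °C) should displace chloride from it by addition–elimination, which rejoins the route at 9.

**Step 9.** The elimination may give a large share of the E isomer, whose cycloadduct cannot undergo the syn elimination. DBU may also shift the double bond to the allylic sulfoxide, which would be lost by sulfoxide–sulfenate rearrangement. Fallback by olefination instead of dehydration: 11 is deprotonated with LiN(iPr)2 (2 equiv, THF, −78 °C) and phosphorylated with ClP(O)(OEt)2 to give diethyl [chloro(phenylsulfinyl)methyl]phosphonate F8. Horner–Wadsworth–Emmons reaction of this phosphonate (NaH, THF, then 12) should place the methyl group trans to the sulfinyl group and rejoins the route at 15.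

**Step 1.** The electron-rich hydroquinone product may be oxidised further by persulfate, and conversion in Elbs oxidations is often incomplete. Fallback through a quinone: 1 is esterified (MeOH, H2SO4) to methyl 2-hydroxy-3-methoxybenzoate F9. Teuber oxidation with K2NO(SO3)2 (aqueous KH2PO4, acetone) should occur at the free para position and give methyl 5-methoxy-3,6-dioxocyclohexa-1,4-diene-1-carboxylate F10. Reduction with aqueous Na2S2O4 rejoins the route at 4.

**Step 11.** On warming, BCl3 may begin to cleave the ring A methyl ether or the methyl ester, or the chelated benzyl ester may be cleaved incompletely. Fallback by hydrogenolysis instead of Lewis acid cleavage: 18 is treated with H2 (1 atm) and Pd/C (zerovalent palladium on carbon) in ethyl acetate without added base. This should remove both benzyl groups as toluene and give 19 directly; the aryl chloride is expected to survive in the absence of base, and the reaction would be stopped once the benzyl groups are gone.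

## Further compounds

F1 | step 10 | benzyl 4-hydroxy-6-methyl-2-oxo-2H-pyran-3-carboxylate | Cc1cc(O)c(C(=O)OCc2ccccc2)c(=O)o1
F2 | step 10 | benzyl 6-methyl-4-[(4-methylbenzenesulfonyl)oxy]-2-oxo-2H-pyran-3-carboxylate | Cc1cc(OS(=O)(=O)c2ccc(C)cc2)c(C(=O)OCc2ccccc2)c(=O)o1
F3 | step 10 | benzyl 4-[4-(benzyloxy)-2-methoxy-6-(methoxycarbonyl)phenoxy]-6-methyl-2-oxo-2H-pyran-3-carboxylate | Cc1cc(Oc2c(OC)cc(OCc3ccccc3)cc2C(=O)OC)c(C(=O)OCc2ccccc2)c(=O)o1
F4 | step 10 | benzyl 6-[4-(benzyloxy)-2-methoxy-6-(methoxycarbonyl)phenoxy]-3-chloro-2-methoxy-4-methylbenzoate | COC(=O)c1cc(OCc2ccccc2)cc(OC)c1Oc1cc(C)c(Cl)c(OC)c1C(=O)OCc1ccccc1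
F5 | step 7 | benzyl 3-[4-(benzyloxy)-2-methoxy-6-(methoxycarbonyl)phenoxy]-2-[benzyloxy(tert-butyldimethylsilyloxy)methylidene]but-3-enoate | C=C(Oc1c(OC)cc(OCc2ccccc2)cc1C(=O)OC)C(C(=O)OCc1ccccc1)=C(OCc1ccccc1)O[Si](C)(C)C(C)(C)C
F6 | step 7 | benzyl 2-[4-(benzyloxy)-2-methoxy-6-(methoxycarbonyl)phenoxy]-6-(benzyloxy)-6-(tert-butyldimethylsilyloxy)-5-chloro-4-methyl-5-(phenylsulfinyl)cyclohex-1-ene-1-carboxylate | COC(=O)c1cc(OCc2ccccc2)cc(OC)c1OC1=C(C(=O)OCc2ccccc2)C(OCc2ccccc2)(O[Si](C)(C)C(C)(C)C)C(Cl)(S(=O)c2ccccc2)C(C)C1
F7 | step 6 | dibenzyl 2-(1-chloroethylidene)propanedioate | CC(Cl)=C(C(=O)OCc1ccccc1)C(=O)OCc1ccccc1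
F8 | step 9 | diethyl [chloro(phenylsulfinyl)methyl]phosphonate | CCOP(=O)(OCC)C(Cl)S(=O)c1ccccc1
F9 | step 1 | methyl 2-hydroxy-3-methoxybenzoate | COC(=O)c1cccc(OC)c1O
F10 | step 1 | methyl 5-methoxy-3,6-dioxocyclohexa-1,4-diene-1-carboxylate | COC(=O)C1=CC(=O)C=C(OC)C1=O
F0 | step 11 | none | none
A1 | alternative 1 | tert-butyl 3-chloro-6-[2-hydroxy-6-(methoxycarbonyl)-4-(triisopropylsilyloxy)phenoxy]-2-methoxy-4-methylbenzoate | COC(=O)c1cc(O[Si](C(C)C)(C(C)C)C(C)C)cc(O)c1Oc1cc(C)c(Cl)c(OC)c1C(=O)OC(C)(C)C
A2 | alternative 1 | methyl 3-[2-(tert-butoxycarbonyl)-4-chloro-3-methoxy-5-methylphenoxy]-2-(diazoacetyl)prop-2-enoate | COC(=O)C(=COc1cc(C)c(Cl)c(OC)c1C(=O)OC(C)(C)C)C(=O)C=[N+]=[N-]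
A3 | alternative 1 | (triisopropylsilyloxy)acetylene | C#CO[Si](C(C)C)(C(C)C)C(C)C
A4 | alternative 2 | 3-chloro-6-[2-(dimethoxymethyl)-6-methoxy-4-(methoxymethoxy)phenoxy]-2-methoxy-4-methylbenzoic acid | COCOc1cc(OC)c(Oc2cc(C)c(Cl)c(OC)c2C(=O)O)c(C(OC)OC)c1
A5 | alternative 2 | 4-chloro-3-methoxy-5-methyl-2-(trimethylsilyl)phenyl trifluoromethanesulfonate | COc1c(Cl)c(C)cc(OS(=O)(=O)C(F)(F)F)c1[Si](C)(C)C
A6 | alternative 2 | 2-(dimethoxymethyl)-6-methoxy-4-(methoxymethoxy)phenol | COCOc1cc(OC)c(O)c(C(OC)OC)c1
A7 | alternative 3 | benzyl 6-[4-(benzyloxy)-2-methoxy-6-(methoxycarbonyl)phenoxy]-3-chloro-2-methoxy-4-methylbenzoate | COC(=O)c1cc(OCc2ccccc2)cc(OC)c1Oc1cc(C)c(Cl)c(OC)c1C(=O)OCc1ccccc1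
A8 | alternative 3 | benzyl 4-[4-(benzyloxy)-2-methoxy-6-(methoxycarbonyl)phenoxy]-6-methyl-2-oxo-2H-pyran-3-carboxylate | Cc1cc(Oc2c(OC)cc(OCc3ccccc3)cc2C(=O)OC)c(C(=O)OCc2ccccc2)c(=O)o1
A9 | alternative 3 | 2-chloro-1,1-dimethoxyethene | COC(OC)=CCl
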